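(The constants are those of an exercise; the result is computed.)

I decided to leave the baths and feeds as they were set and to hand over the bench with a single clock for reading the flasks.

    starting material + reagent + product → 2 product (k1 = 5300 /M²/s, Ea1 = 14.0 kJ/mol)
    starting material + reagent → product (k2 = 1.4 /M/s, Ea2 = 50.0 kJ/mol)
    2 starting material → homo dimer (k3 = 23 /M/s, Ea3 = 42.0 kJ/mol)
    starting material + product ⇌ idle adduct, settled at all times (K4 = 360 /M, ΔH4 = −59.0 kJ/mol)
    (constants at 5 °C)

| setting | north-east | north | east | north-west | west |
|---|---|---|---|---|---|
| starting material | 0.0050 M | 0.0050 M | 0.0050 M | 0.0050 M | 0.0050 M (fed, over 12 s) |
| reagent | 5.25 mM | 5.25 mM | 5.25 mM (fed, over 12 s) | 5.25 mM (fed, over 12 s) | 5.25 mM |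
| temperature | 5 °C |  |  | 5 °C | 5 °C |
| time | 15 s | 15 s | 15 s | 15 s | 15 s |
| remark | everything together at the start | everything together at the start at −15 °C, warmed to 5 °C at 12 s | the addition at −15 °C, then warmed to 5 °C; the feed brings no volume worth counting | all else is in the flask from the start; the feed brings no volume worth counting | all else is in the flask from the start; the feed brings no volume worth counting |

- in percentages every species weighs as the starting material in it: one homo dimer or idle adduct counts as two
- for product the idle adduct is counted in
- two of one species on the left: rate k times its square, two consumed each time
- the constants hold at 5 °C; other temperatures follow from the activation energies and enthalpies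
- in an amount of product, one idle adduct counts as one product

- the flask with the highest amount of homo dimer, in percent of the starting material charged ("all alike" if they lie within 1.5 percentage points) (north-east / north / east / north-west / west / all alike)
- final homo dimer, as a percentage of the starting material charged, in north-east
- final homo dimer, as a percentage of the starting material charged, in north
- final homo dimer, as a percentage of the starting material charged, in east
- final homo dimer, as a percentage of the starting material charged, in north-west
- final homo dimer, as a percentage of the starting material charged, in west

What you will find in these flasks is starting material turning into homo dimer. In north-east at the start, the homo dimer step used starting material 31.3 times as fast as the step to product; this is the selectivity factor. It falls in step with c(starting material) while c(reagent) holds, and I chose, as a simplification that gives a rough figure, to reckon on the homo dimer step by itself and to set the product and adduct steps aside. My clock was the first half-life of the starting material by the homo dimer step alone, and the fraction remaining follows from it: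

τ = 1/(2 · 23 /M/s · 0.0050 M) = 4.35 s

remaining = 1/(1 + 15 s/τ) = 22.5%

With the reagent in full, the ratio had drifted by then to 7.03. I left word not to touch the baths, because at −15 °C the homo dimer rate constant was a quarter of its warm value:

k cold = 5.63 /M/s, τ cold = 17.8 s

remaining in north and east = 1/(1 + 12 s/τ cold + (15 s − 12 s)/τ) = 42.3%

So I expected about 77.5% homo dimer in north-east and north-west, and 57.7% in north and east. The clock could not separate the flasks within each pair, and I did not reckon west, whose starting material is fed.

The forecast gave 71% in north-east, 56% in north, 56.5% in east, 74.5% in north-west and 54% in west, with north-west highest, holding that “dimer is set mainly by how long and how warm the starting material sits at high concentration”. Its north-west figure stood below mine.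

The flasks gave 72.6% in north-east, 55.8% in north, 56.7% in east, 76.0% in north-west and 55.1% in west, with north-west highest. In north-west, 21% of the starting material stood unbound at 15.0 s against my 22.5%, and the homo dimer step was then using it 6.7 times as fast as the step to product, against my drifted 7.03. A neighbour like north-west kept at −20 °C has a clock of 26.1 s, which leaves 63.5%, and that flask held 63% unbound.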